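**Strategy.** Ring A is disconnected across C2–C3 and C1–C6 into a two-carbon alkoxy ynone (C1 and C2, with the butanoyl group) and a four-carbon ketene acetal silyl dienol ether (C3–C6). Their cycloaddition, followed by loss of methanol, should build the benzene ring with five substituents in place and the three ring A oxygens already told apart by origin. O at C6 (between C1 and the C5 methyl) arrives as OCH3, O at C4 as a silyl ether that becomes free OH, and O at C2 as an isopropyl ether removable beside OCH3. C3 stays free for the methylene bridge to the acetylfilicinic acid ring, attached last through a Mannich base.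

Key step: step 6

Remarks on the chemistry:
- Ring A numbering: C1 butanoyl, C2 OH, C3 bridge, C4 OH, C5 CH3, C6 OCH3. Both O at C2 and O at C6 flank C1; the methylated one is O at C6, which also flanks the C5 methyl.
- Acetylfilicinic acid and the target are drawn as the enol tautomers of the target SMILES; these tautomers interconvert freely.
- The dichlorovinyl ether is assumed to form as the E isomer (anti addition); its geometry does not matter for the next step.
- The ynone is made by acylating the alkoxyacetylide with commercial N-methoxy-N-methylbutanamide, which avoids an acid-labile propargylic alcohol and an oxidation.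

Step 1
Reactants: 1 trimethyl orthopropionate (1,1,1-trimethoxypropane)
Product: 2 1,1-dimethoxyprop-1-ene
Conditions: Al(OCH3)3 (cat.), neat, ca. 200 °C, CH3OH removed by fractional distillation
Reagents that add atoms: none
Why: Lewis-acid-catalysed thermal dealcoholation of an orthoester (beta-elimination of methanol from the dimethoxycarbenium ion) can only remove a C2 hydrogen, so a single ketene acetal should form and is driven over by distilling out methanol.

Step 2
Reactants: 2 1,1-dimethoxyprop-1-ene
Product: 3 4,4-dimethoxy-3-methylbut-3-en-2-one
Conditions: AcCl, pyridine, Et2O, 0 °C → rt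
Reagents that add atoms: acetyl chloride, CC(Cl)=O
Why: C-acylation of a ketene acetal by an acid chloride (addition then loss of a proton) should give the acyl ketene acetal, pyridine removing the acidic proton of the dimethoxycarbenium intermediate before chloride can demethylate it and being too weak a base to turn acetyl chloride into ketene.

Step 3
Reactants: 3 4,4-dimethoxy-3-methylbut-3-en-2-one
Product: 5 1,1-dimethoxy-2-methyl-3-(trimethylsilyloxy)buta-1,3-diene, via lithium dienolate 4 (not isolated)
Conditions: LiN(iPr)2, THF, −78 °C; Me3SiCl, −78 → 0 °C; non-aqueous work-up, distillation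
Reagents that add atoms: chlorotrimethylsilane, C[Si](C)(C)Cl
Why: kinetic enolisation at the acetyl CH3, the only enolisable position, followed by O-silylation of the cross-conjugated enolate is the standard preparation of 1,1-dialkoxy-3-siloxybuta-1,3-dienes.

Step 4
Reactants: 6 trichloroethylene
Product: 8 (E)-1,2-dichloro-1-(propan-2-yloxy)ethene, via dichloroethyne 7 (not isolated)
Conditions: KH, iPrOH, THF, 0 °C; then 6, −50 °C → rt
Reagents that add atoms: propan-2-ol, CC(C)O
Why: the alkoxide dehydrochlorinates trichloroethylene and the alcohol then adds anti to the dichloroethyne so formed (net vinylic substitution), the established route to 1,2-dichlorovinyl ethers of secondary alcohols.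

Step 5
Reactants: 8 (E)-1,2-dichloro-1-(propan-2-yloxy)ethene; 9 N-methoxy-N-methylbutanamide
Product: 12 1-(propan-2-yloxy)hex-1-yn-3-one, via lithium isopropoxyacetylide 10 (not isolated), via lithium tetrahedral adduct 11 (not isolated)
Conditions: n-BuLi (2.05 equiv), THF, −78 → −40 °C; then 9, −78 → −20 °C; cold 1 M aq. HCl/Et2O quench, fast phase separation
Reagents that add atoms: none
Why: dehydrochlorination and chlorine-lithium exchange give the alkoxyacetylide, and the Weinreb ketone synthesis stops at the ynone because the chelated adduct survives until the cold acidic quench, which also keeps the liberated amine from adding to the product.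

Step 6
Reactants: 5 1,1-dimethoxy-2-methyl-3-(trimethylsilyloxy)buta-1,3-diene; 12 1-(propan-2-yloxy)hex-1-yn-3-one
Product: 15 1-[4-hydroxy-2-methoxy-3-methyl-6-(propan-2-yloxy)phenyl]butan-1-one, via cyclohexa-1,4-diene cycloadduct 13 (not isolated), via aryl trimethylsilyl ether 14 (not isolated)
Conditions: 5 (1.5 equiv), PhMe (concentrated), 25 → 50 °C, argon; then 1 M aq. HCl, THF, 0 °C
Reagents that add atoms: none
Why: Proposed new method: the CH2 terminus of diene 5, made strongly nucleophilic by the two methoxy groups and the siloxy group, should attack the isopropoxy-bearing carbon of ynone 12, which is electrophilic both as the beta carbon of the ynone and as the oxygen-bound carbon of an ynol ether, so the C2-C3 bond forms first. The allenolate carbon then closes ring A on the dimethoxycarbenium carbon (C1-C6 bond), a 6-exo-trig closure in the stepwise Michael/Mukaiyama picture or the second bond of a strongly asynchronous Diels-Alder reaction. Cycloadduct 13 carries a ketal carbon between two sp2 carbons and a ring CH2 opposite, so 1,4-elimination of methanol should give arene 14, and dilute acid frees phenol 15; no stereocentre remains. The closest known reaction type is the Diels-Alder/aromatisation of 1,1-dialkoxy-3-siloxybuta-1,3-dienes with ynones and acetylenic esters to resorcinol monoethers, whereas a dienophile with an alkoxy donor on the reacting alkyne carbon is untested, hence the mild temperature, kept below the point at which an isopropyl ynol ether loses propene. The step needs head-to-tail regioselectivity (OCH3 next to C1) and reaction at C≡C and not at C=O. The first is secured by the matched polarisation just described and the second by the ketone being deactivated as the carbonyl of an alkynylogous ester.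

Step 7
Reactants: 15 1-[4-hydroxy-2-methoxy-3-methyl-6-(propan-2-yloxy)phenyl]butan-1-one
Product: 16 1-(4,6-dihydroxy-2-methoxy-3-methylphenyl)butan-1-one
Conditions: BCl3 (3 equiv), CH2Cl2, −78 → 0 °C; aq. NaHCO3
Reagents that add atoms: none
Why: Lewis-acid dealkylation of an aryl isopropyl ether ortho to a carbonyl group should be much faster than cleavage of the aryl methyl ether because chloride takes the secondary alkyl group through a cation-like transition state, and boron chelation of the new phenoxide with the ketone then shields the remaining OCH3.

Step 8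
Reactants: 16 1-(4,6-dihydroxy-2-methoxy-3-methylphenyl)butan-1-one
Product: 17 1-{3-[(dimethylamino)methyl]-2,4-dihydroxy-6-methoxy-5-methylphenyl}butan-1-one
Conditions: CH2=N(CH3)2 I (1.05 equiv), Et3N, CH2Cl2, 0 °C → rt
Reagents that add atoms: N,N-dimethylmethyleneiminium iodide, C=[N+](C)C.[I-]
Why: Mannich reaction with a preformed iminium salt should aminomethylate C3, the only free ring position, which lies between two hydroxyl groups, so no regioisomer or second substitution is possible.

Step 9
Reactants: 18 2,4,6-trihydroxyacetophenone
Product: 19 2-acetyl-3,5-dihydroxy-6,6-dimethylcyclohexa-2,4-dien-1-one (acetylfilicinic acid)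
Conditions: NaOCH3 (3.5 equiv), CH3I (2.2 equiv), CH3OH, 0 °C → rt; then aq. HCl
Reagents that add atoms: iodomethane, CI
Why: dearomatising geminal C-methylation of an acylphloroglucinol polyanion at one ring carbon is the classical entry to acylfilicinic acids, the second methyl group entering at the same carbon because the monomethylated anion is the more nucleophilic.

Step 10
Reactants: 17 1-{3-[(dimethylamino)methyl]-2,4-dihydroxy-6-methoxy-5-methylphenyl}butan-1-one; 19 acetylfilicinic acid
Product: 21 aspidin AB, 2-acetyl-4-[(3-butanoyl-2,6-dihydroxy-4-methoxy-5-methylphenyl)methyl]-3,5-dihydroxy-6,6-dimethylcyclohexa-2,4-dien-1-one, via ortho-quinone methide 20 (not isolated)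
Conditions: 19 (1.2 equiv), 1,4-dioxane, 90 °C, argon stream; dilute aq. HCl wash
Reagents that add atoms: none
Why: the acidic triketone protonates the Mannich base, thermal loss of dimethylamine gives an ortho-quinone methide, and Michael addition of the only nucleophilic ring carbon of 19 (the CH between its two enolic oxygens) should give the unsymmetrical methylene-bridged dimer without homo-coupling, since no ring A molecule has a free nucleophilic position.

**Compound list**
1 | trimethyl orthopropionate (1,1,1-trimethoxypropane) | CCC(OC)(OC)OC | starting material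
2 | 1,1-dimethoxyprop-1-ene | CC=C(OC)OC | intermediate
3 | 4,4-dimethoxy-3-methylbut-3-en-2-one | CC(=O)C(C)=C(OC)OC | intermediate
4 | lithium 4,4-dimethoxy-3-methylbuta-1,3-dien-2-olate | [Li+].[O-]C(=C)C(C)=C(OC)OC | intermediate
5 | 1,1-dimethoxy-2-methyl-3-(trimethylsilyloxy)buta-1,3-diene | COC(OC)=C(C)C(=C)O[Si](C)(C)C | intermediate
6 | trichloroethylene | ClC=C(Cl)Cl | starting material
7 | dichloroethyne | ClC#CCl | intermediate
8 | (E)-1,2-dichloro-1-(propan-2-yloxy)ethene | Cl/C=C(/Cl)OC(C)C | intermediate
9 | N-methoxy-N-methylbutanamide | CCCC(=O)N(C)OC | starting material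
10 | lithium (propan-2-yloxy)ethynide | [Li+].[C-]#COC(C)C | intermediate
11 | lithium 3-[methoxy(methyl)amino]-1-(propan-2-yloxy)hex-1-yn-3-olate (racemic) | [Li+].CCCC([O-])(N(C)OC)C#COC(C)C | intermediate
12 | 1-(propan-2-yloxy)hex-1-yn-3-one | CCCC(=O)C#COC(C)C | intermediate
13 | 1-[6,6-dimethoxy-5-methyl-2-(propan-2-yloxy)-4-(trimethylsilyloxy)cyclohexa-1,4-dien-1-yl]butan-1-one | CCCC(=O)C1=C(OC(C)C)CC(O[Si](C)(C)C)=C(C)C1(OC)OC | intermediate
14 | 1-[2-methoxy-3-methyl-6-(propan-2-yloxy)-4-(trimethylsilyloxy)phenyl]butan-1-one | CCCC(=O)c1c(OC(C)C)cc(O[Si](C)(C)C)c(C)c1OC | intermediate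
15 | 1-[4-hydroxy-2-methoxy-3-methyl-6-(propan-2-yloxy)phenyl]butan-1-one | CCCC(=O)c1c(OC(C)C)cc(O)c(C)c1OC | intermediate
16 | 1-(4,6-dihydroxy-2-methoxy-3-methylphenyl)butan-1-one | CCCC(=O)c1c(O)cc(O)c(C)c1OC | intermediate
17 | 1-{3-[(dimethylamino)methyl]-2,4-dihydroxy-6-methoxy-5-methylphenyl}butan-1-one | CCCC(=O)c1c(O)c(CN(C)C)c(O)c(C)c1OC | intermediate
18 | 2,4,6-trihydroxyacetophenone | CC(=O)c1c(O)cc(O)cc1O | starting material
19 | 2-acetyl-3,5-dihydroxy-6,6-dimethylcyclohexa-2,4-dien-1-one (acetylfilicinic acid) | CC(=O)C1=C(O)C=C(O)C(C)(C)C1=O | intermediate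
20 | 4-butanoyl-3-hydroxy-5-methoxy-6-methyl-2-methylidenecyclohexa-3,5-dien-1-one | CCCC(=O)C1=C(O)C(=C)C(=O)C(C)=C1OC | intermediate
21 | aspidin AB | CCCC(=O)c1c(O)c(CC2=C(O)C(C)(C)C(=O)C(C(C)=O)=C2O)c(O)c(C)c1OC | target

**Count.** Total: 10 steps. Longest linear sequence: 7 steps (steps 1, 2, 3, 6, 7, 8, 10).

**Steps most likely to fail**

1. Step 6. The alkoxy donor may make the alkyne too poor a dienophile, and on warming the ynol ether may lose propene to an acyl ketene. The ketene acetal end of the diene may also add [2+2], or the diene may attack the ketone carbonyl. The fallback uses known chemistry, sets out from amide 9 and diene 5, and returns at phenol 16. HC≡CMgBr adds to 9 (THF, 0 °C) to give hex-1-yn-3-one F1. Diene 5 and F1 then undergo the established thermal Diels-Alder/aromatisation of this diene class with a terminal ynone (PhMe, 60–80 °C; dilute HCl) to give 1-(4-hydroxy-2-methoxy-3-methylphenyl)butan-1-one F2. Pivaloyl chloride and pyridine give 4-butanoyl-3-methoxy-2-methylphenyl 2,2-dimethylpropanoate F3. Ketone-directed ortho C–H hydroxylation (Pd(OAc)2 cat., K2S2O8, CF3CO2H/(CF3CO)2O) at the only free ortho position gives 4-butanoyl-5-hydroxy-3-methoxy-2-methylphenyl 2,2-dimethylpropanoate F4. K2CO3 in CH3OH removes the pivalate and gives 16, so step 7 is not needed.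

2. Step 5. The push-pull ynone may be lost by conjugate addition of the liberated N,O-dimethylhydroxylamine or by hydration of the ynol ether during the quench, and excess n-BuLi may consume the amide. The fallback sets out from dichlorovinyl ether 8 (through acetylide 10, made as in step 5) and returns at ynone 12. Acetylide 10 is added to butanal (CCCC=O) at −78 °C and worked up with NaHCO3 to give racemic 1-(propan-2-yloxy)hex-1-yn-3-ol F5. This is oxidised with MnO2 in CH2Cl2 at room temperature to 12, so no amine is present at any point.

3. Step 10. Heating may be too mild to expel dimethylamine, or hot enough to scramble the methylene bridge between the two ring types and to close a xanthene by dehydration. The fallback swaps the roles of the partners; it sets out from acetylfilicinic acid 19 and phenol 16 and returns at target 21. Acid 19 is aminomethylated with CH2=N(CH3)2 I and Et3N in CH2Cl2 to give 2-acetyl-4-[(dimethylamino)methyl]-3,5-dihydroxy-6,6-dimethylcyclohexa-2,4-dien-1-one F6. This base loses dimethylamine at 20–40 °C in CH3OH to a methylidene triketone that is trapped at C3 of 16 to give 21; step 8 is then not needed.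

**Further compounds**
F1 | step 6 | hex-1-yn-3-one | CCCC(=O)C#C
F2 | step 6 | 1-(4-hydroxy-2-methoxy-3-methylphenyl)butan-1-one | CCCC(=O)c1ccc(O)c(C)c1OC
F3 | step 6 | 4-butanoyl-3-methoxy-2-methylphenyl 2,2-dimethylpropanoate | CCCC(=O)c1ccc(OC(=O)C(C)(C)C)c(C)c1OC
F4 | step 6 | 4-butanoyl-5-hydroxy-3-methoxy-2-methylphenyl 2,2-dimethylpropanoate | CCCC(=O)c1c(O)cc(OC(=O)C(C)(C)C)c(C)c1OC
F5 | step 5 | 1-(propan-2-yloxy)hex-1-yn-3-ol (racemic) | CCCC(O)C#COC(C)C
F6 | step 10 | 2-acetyl-4-[(dimethylamino)methyl]-3,5-dihydroxy-6,6-dimethylcyclohexa-2,4-dien-1-one | CN(C)CC1=C(O)C(C)(C)C(=O)C(C(C)=O)=C1O
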